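**Assumption:** the stereocentre in the target SMILES is (S), and (S)-3-(4-hydroxyphenyl)lactic acid (the L-tyrosine-derived hydroxy acid) is purchasable; if not, it is one step from L-tyrosine (NaNO2, aq. H2SO4, retention).

## Retrosynthetic overview

1. Target ⇒ fully protected ketone (2 × aryl-OMOM, 2 × OTBS) by one global acidic deprotection.
2. Aryl–C(=O) disconnection: aryllithium (from an aryl bromide by Br/Li exchange) + Weinreb amide of (S)-3-(4-hydroxyphenyl)lactic acid. The only stereocentre is bought (chiral pool) and never touched.
3. Aryl bromide ⇐ 2,4,6-tribromoresorcinol: MOM protection, then two successive Br/Li exchange–prenylations (first the Br between the two OMOM groups, then one of two symmetry-equivalent Br atoms).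
4. No rings are formed; both benzene rings come from the starting materials.

## Route

**Step 1**
Reactants: 1, 2,4,6-tribromoresorcinol
Product: 2, 1,3,5-tribromo-2,4-bis(methoxymethoxy)benzene
Conditions: MOMCl (3 equiv), i-Pr2NEt (4 equiv), CH2Cl2, 0 °C → rt
Reagents that add atoms: chloromethyl methyl ether (MOMCl), COCCl
Why: O-alkylation of the two acidic phenols gives MOM acetals that tolerate organolithiums, cannot undergo retro-Brook migration and come off in mild acid; no stereocentre involved.

**Step 2**
Reactants: 2, tribromo bis-MOM ether; 3, prenyl bromide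
Product: 4, 1,5-dibromo-2,4-bis(methoxymethoxy)-3-(3-methylbut-2-en-1-yl)benzene
Conditions: n-BuLi (0.98 equiv), THF, −78 °C; CuI (0.5 equiv); prenyl bromide (1.3 equiv), −78 → 0 °C
Reagents that add atoms: prenyl bromide (3), CC(C)=CCBr
Why: Bromine–lithium exchange goes to the bromine flanked by two chelating OMOM groups (the most stabilised aryllithium; a slight deficit of BuLi lets ArLi/ArBr equilibrate to it), and Cu-mediated SN2 allylation gives the linear prenyl group.

**Step 3**
Reactants: 4, dibromo mono-prenyl arene; 3, prenyl bromide
Product: 5, 1-bromo-2,4-bis(methoxymethoxy)-3,5-bis(3-methylbut-2-en-1-yl)benzene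
Conditions: n-BuLi (1.0 equiv), THF, −78 °C; CuI (0.5 equiv); prenyl bromide (1.3 equiv), −78 → 0 °C
Reagents that add atoms: prenyl bromide (3), CC(C)=CCBr
Why: The two remaining bromines are symmetry-equivalent, so mono Br/Li exchange is regiochemically unambiguous; transmetalation to copper before allylation suppresses ArLi/ArBr scrambling and over-prenylation.

**Step 4**
Reactants: 6, (S)-2-hydroxy-3-(4-hydroxyphenyl)propanoic acid
Product: 7, (S)-2-hydroxy-3-(4-hydroxyphenyl)-N-methoxy-N-methylpropanamide
Conditions: MeNHOMe·HCl (1.5 equiv), EDC·HCl, HOBt, N-methylmorpholine, DMF, 0 °C → rt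
Reagents that add atoms: N,O-dimethylhydroxylamine hydrochloride, CNOC.Cl
Why: Carbodiimide/HOBt amidation (Weinreb amide formation) in which the amine outcompetes the phenol and secondary OH; the (S) centre is carried over from the chiral pool with no bond to it made or broken.

**Step 5**
Reactants: 7, Weinreb amide diol
Product: 8, (S)-2-(tert-butyldimethylsilyloxy)-3-[4-(tert-butyldimethylsilyloxy)phenyl]-N-methoxy-N-methylpropanamide
Conditions: TBSCl (3 equiv), imidazole (6 equiv), DMF, rt
Reagents that add atoms: tert-butyldimethylsilyl chloride (TBSCl), CC(C)(C)[Si](C)(C)Cl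
Why: Corey silylation caps both the phenol and the α-hydroxyl in one operation, removing acidic protons before the organolithium step; configuration is unaffected.

**Step 6**
Reactants: 5, aryl bromide (1.2 equiv); 8, bis-TBS Weinreb amide (1.0 equiv)
Product: 9, (S)-1-[2,4-bis(methoxymethoxy)-3,5-bis(3-methylbut-2-en-1-yl)phenyl]-2-(tert-butyldimethylsilyloxy)-3-[4-(tert-butyldimethylsilyloxy)phenyl]propan-1-one
Conditions: 5, n-BuLi (1.15 equiv), THF, −78 °C, 20 min; then 8, −78 → −20 °C; sat. NH4Cl
Reagents that add atoms: none (only the two numbered reactants)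
Why: Br/Li exchange at −78 °C is faster than deprotonation of the prenyl CH2 groups, and Weinreb ketone synthesis stops at the chelated tetrahedral intermediate (no over-addition); the α-silyloxy stereocentre is not enolised at low temperature, so (S) is retained.

**Step 7**
Reactants: 9, fully protected ketone
Product: 10, lespeflorin C6, (S)-1-[2,4-dihydroxy-3,5-bis(3-methylbut-2-en-1-yl)phenyl]-2-hydroxy-3-(4-hydroxyphenyl)propan-1-one
Conditions: aq. HCl (about 1 M final), MeOH–THF, 40–45 °C, Ar, monitored to completion
Reagents that add atoms: none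
Why: Acid-catalysed acetal methanolysis (2 × MOM) and acidic desilylation (alkyl and aryl TBS) happen in one pot under conditions routinely used for MOM removal from prenylated polyphenols, mild enough to spare the prenyl alkenes and the α-ketol stereocentre.

## Compound list

1 | 2,4,6-tribromobenzene-1,3-diol (2,4,6-tribromoresorcinol) | Oc1c(Br)cc(Br)c(O)c1Br | starting material
2 | 1,3,5-tribromo-2,4-bis(methoxymethoxy)benzene | COCOc1c(Br)cc(Br)c(OCOC)c1Br | intermediate
3 | prenyl bromide (1-bromo-3-methylbut-2-ene) | CC(C)=CCBr | starting material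
4 | 1,5-dibromo-2,4-bis(methoxymethoxy)-3-(3-methylbut-2-en-1-yl)benzene | COCOc1c(Br)cc(Br)c(OCOC)c1CC=C(C)C | intermediate
5 | 1-bromo-2,4-bis(methoxymethoxy)-3,5-bis(3-methylbut-2-en-1-yl)benzene | COCOc1c(Br)cc(CC=C(C)C)c(OCOC)c1CC=C(C)C | intermediate
6 | (S)-2-hydroxy-3-(4-hydroxyphenyl)propanoic acid | OC(=O)[C@@H](O)Cc1ccc(O)cc1 | starting material
7 | (S)-2-hydroxy-3-(4-hydroxyphenyl)-N-methoxy-N-methylpropanamide | CON(C)C(=O)[C@@H](O)Cc1ccc(O)cc1 | intermediate
8 | (S)-2-(tert-butyldimethylsilyloxy)-3-[4-(tert-butyldimethylsilyloxy)phenyl]-N-methoxy-N-methylpropanamide | CON(C)C(=O)[C@@H](O[Si](C)(C)C(C)(C)C)Cc1ccc(O[Si](C)(C)C(C)(C)C)cc1 | intermediate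
9 | (S)-1-[2,4-bis(methoxymethoxy)-3,5-bis(3-methylbut-2-en-1-yl)phenyl]-2-(tert-butyldimethylsilyloxy)-3-[4-(tert-butyldimethylsilyloxy)phenyl]propan-1-one | CC(C)=CCc1cc(C(=O)[C@@H](O[Si](C)(C)C(C)(C)C)Cc2ccc(O[Si](C)(C)C(C)(C)C)cc2)c(OCOC)c(CC=C(C)C)c1OCOC | intermediate
10 | lespeflorin C6, (S)-1-[2,4-dihydroxy-3,5-bis(3-methylbut-2-en-1-yl)phenyl]-2-hydroxy-3-(4-hydroxyphenyl)propan-1-one | CC(C)=CCc1cc(C(=O)[C@@H](O)Cc2ccc(O)cc2)c(O)c(CC=C(C)C)c1O | target

## Summary

Total steps: 7. Longest linear sequence: 5 (1 → 2 → 4 → 5 → 9 → 10); the amide branch (6 → 7 → 8) is 2 steps.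

Three steps most likely to fail, with fallbacks:

1. **Step 7 (global deprotection).** Risks are acid-promoted cyclisation of the ortho-prenyl phenols to dimethylchromans, slow aryl-TBS cleavage, and α-ketol epimerisation or isomerisation. Fallback: run steps 2–3 with allyl bromide instead of prenyl bromide, carry acid-robust allyl groups through coupling and deprotection, and install both prenyl groups last by double cross-metathesis with 2-methyl-2-butene (Grubbs II) on the free polyphenol.
2. **Step 2 (regioselective Br/Li exchange and alkylation at the crowded position between the OMOM groups).** Risks are exchange at the other bromines or sluggish allylation. Fallback: drop halogen–metal exchange for directed ortho-metalation. Start from 1,3-bis(methoxymethoxy)benzene, lithiate at the position between the two OMOM groups (n-BuLi) and prenylate, then use s-BuLi/TMEDA ortho-lithiations for the second prenylation and for the acylation.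
3. **Step 6 (aryllithium + Weinreb amide).** Risks are incomplete addition to the hindered α-OTBS amide, or quenching of the aryllithium by the benzylic/allylic prenyl protons. Fallback: reduce 8 to the α-silyloxy aldehyde (DIBAL-H, −78 °C), add the aryllithium or aryl Grignard to the aldehyde, and oxidise the resulting carbinol with Dess–Martin periodinane. This two-step addition/oxidation gives the same ketone 9.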